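## Structural features

Compound 22 is a 3,4-dihydroisocoumarin (isochroman-1-one). Aromatic ring A (C4a, C5, C6, C7, C8, C8a) is fused through the C4a–C8a edge to the six-membered δ-lactone ring B (C1, O2, C3, C4). Ring A carries phenols at C6 and C8, the latter next to the C1 carbonyl, so C1/C6/C8 form the oxygenation pattern of a resorcylate. C3 is the only stereocentre of the bicycle and bears an unbranched eleven-carbon chain with a secondary carbinol at C6'. CIP analysis of the structure gives 3R and 6'S, and the numbered compounds below were checked against it. The two stereocentres are six carbon atoms apart, so neither can direct the other and their diastereomers will be very hard to separate. Each must therefore be introduced with high absolute control, and this, not the ring construction, is the real difficulty. The fragile points are the lactone (opened by hydroxide or alkoxide), the oxidation-prone resorcinol ring, and the free secondary alcohol, which must be masked through organometallic, acylating and silyl ketene acetal chemistry. The key step uses the fact that the shared C4a–C8a bond is also the α,β-bond of an unsaturated δ-lactone, while C5–C6(O)–C7–C8(O) is a four-carbon unit oxygenated at its first and third carbons, as in an acetoacetate-derived diene. Ring A can therefore be grown onto a lactone that already holds C3.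

## Logic of the disconnections

22 ⇒ 21. Only the O–Si bond at C6' is changed. The carbinol has to be masked in front of the acetylide, the allylborane, the acid chloride, bromine and the silyl ketene acetal, and one tert-butyldimethylsilyl group serves for all of them. Nothing is gained in skeleton; the demand is that the final cleavage spares the lactone and the resorcinol, which points to fluoride in a slightly acidic medium.

21 ⇒ 14 + 18. The bonds C4a–C5 and C8–C8a are cut, removing all of ring A except the edge it shares with ring B. The cut is placed there because that edge is the α,β-bond of an unsaturated lactone and the C6/C8 oxygens match a 1,1,3-trioxygenated diene. The gain is large: the arene, both phenols and their positions come from a four-carbon commodity, and the stereochemical problem is confined to a monocyclic lactone. The forward step must place the nucleophilic diene terminus on C4a, must carry a leaving group on C8a to reach the aromatic oxidation level, and must release the phenols unprotected.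

18 ⇒ 16 ⇒ 15. Two O–Si bonds are cut in turn. The demand is O- and not C-silylation and strictly anhydrous handling.

14 ⇒ 12. The C–Br bond at the α-carbon is cut. Bromine can be put on by addition to the enoate and elimination, so the precursor is the parent unsaturated lactone. The elimination must remove the bromide at C4 and not the one at C3, which the acidity of the α-hydrogen secures.

12 ⇒ 11 ⇒ 9 + 10. The ring double bond (C3=C4 of the pyranone) is cut as a metathesis bond, then the ester C–O bond. The ring is thereby reduced to a homoallylic alcohol and a three-carbon acid chloride. The forward ring closure needs a catalyst that accepts an electron-poor acrylate, and high dilution.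

9 ⇒ 7. The bond between the carbinol carbon and the allylic CH2 is cut. This is where the future C3 centre is created. Because the other stereocentre is six carbons away, the forward allyl transfer must be fully reagent-controlled.

7 ⇒ 6 ⇒ 5 ⇒ 2 + 3, and 2 ⇒ 1. The aldehyde is masked as a dimethyl acetal, the saturated chain is traced to an alkyne, and the C(sp)–C(sp3) bond is cut. This takes the C6' centre from the purchased 1 and the remaining four chain carbons from 3. The aldehyde is then released by hydrolysis alone, with no separate deprotection and oxidation. The demands are that the carbinol C–O bond is never broken and that the acetal hydrolysis is mild enough for the silyl ether.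

## Other disconnections considered

Alternative 1: The cut removes O2 from between C1 and C3, giving the ring-contracted, α-racemising indanone A1. In the forward key step a Baeyer–Villiger monooxygenase with O2 and recycled NADPH would oxidise one enantiomer of A1 with migration of the secondary alkyl carbon while the other enantiomer racemises through its enol, giving A2.
- In its favour: ring B and the C3 centre would be made in one catalytic step in water with air as oxidant, and a dynamic kinetic resolution can in principle convert all of the material.
- Against it here: the aryl group competes as the migrating group in benzo-fused ketones; the substrate carries a methoxy group peri to the carbonyl and a long lipophilic hydroxyalkyl tail, far from the small 2-alkylindanones such enzymes usually accept; racemisation needs a pH at which the lactone product is not fully safe; two aryl methyl ethers must then be cleaved by a strong Lewis acid in the presence of the lactone and the free alcohol.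
- Comparison: on structure it is the better plan, since the C3–O bond and the C3 configuration are formed together by a catalyst and not by a stoichiometric chiral borane five steps earlier. On mechanism the chosen cycloaddition is predictable from frontier-orbital polarisation, whereas acceptance, migratory preference and enantiopreference of the enzyme would have to be found by screening. On step economy it is about equal, but its end game is harsher than a desilylation.

Alternative 2: The cut is the C4a–C8a bond, with the lactone C1–O2 bond made afterwards. In the forward key step triethylamine would make the dioxinone carbon of A3 add to the C4a ketone, and mild acid would dehydrate and enolise to the resorcylate A4. Desilylation and capture of the dioxinone carbonyl by the C3 hydroxyl with loss of acetone would then give 22.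
- In its favour: a mild, biomimetic aldol aromatisation whose regiochemistry is fixed by chain connectivity; the C8 phenol and the carboxyl are masked together, the C6 phenol arrives free, and no methyl ethers need cleaving.
- Against it here: both stereocentres and the whole C13 chain must be built into a linear acyl fragment before ring A exists; A3 is a sensitive triketide equivalent needing sequential acylations of the dioxinone; the end game needs desilylation and lactonisation.
- Comparison: on mechanism it is the better plan, because there is no leaving-group elimination and no excess of a labile diene. On structure it is equal, since both plans set the stereocentres outside the key step and both deliver free phenols. On step economy it is worse by several steps and is less convergent.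

Alternative 3: The cut removes the C1 carbonyl by breaking C8a–C1 and C1–O2, giving the homobenzylic alcohol A5. In the forward key step Pd(OAc)2, CO and AgOAc would effect hydroxyl-directed ortho palladation, CO insertion and C–O reductive elimination to A6, the zerovalent palladium being reoxidised by silver.
- In its favour: A5 is very simple (an aryl organometallic plus a terminal epoxide); the two ortho C–H bonds are equivalent, so there is no regiochemical question; the C3 centre is only carried along.
- Against it here: a hydroxyl group is a weak director and the method is best with tertiary alcohols; a secondary homobenzylic alcohol can be oxidised to the ketone by β-hydride elimination at divalent palladium; the electron-rich arene may be oxidised by the silver salt; two methyl ethers must be cleaved at the end, the C6 ether only under forcing conditions.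
- Comparison: on step economy to the bicyclic core it is the better plan. On stereochemistry it is equal, both plans resting on a carbinol set beforehand. On mechanism the chosen plan is safer, because its regiochemistry is built in and the phenols emerge free, whereas the C–H activation of a secondary alcohol is at the edge of the method's scope.

Key step: step 11

Remark on the chemistry: the double-bond geometries of 16, 17 and 18 and the configurations of the transient centres in 13 and 19 are left unspecified, because none survives into 21. Atoms are numbered as in isochroman-1-one and side-chain atoms carry a prime.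

## Route

Step 1
Reactants: 1 (S)-oct-1-yn-3-ol
Product: 2 (3S)-3-(tert-butyldimethylsilyloxy)oct-1-yne
Conditions: TBSCl, imidazole, DMF, 0 °C → rt
Reagents that add atoms: tert-butyldimethylsilyl chloride, CC(C)(C)[Si](C)(C)Cl
Why: Imidazole-promoted silylation of a secondary alcohol (silyl ether formation); the C–O bond is not broken, so the carbinol keeps its S configuration, and the alkyne C–H is untouched.

Step 2
Reactants: 2 (3S)-3-(tert-butyldimethylsilyloxy)oct-1-yne; 3 4-bromo-1,1-dimethoxybutane
Product: 5 (7S)-7-(tert-butyldimethylsilyloxy)-1,1-dimethoxydodec-5-yne, via lithium acetylide 4 (not isolated)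
Conditions: n-BuLi, THF, −78 °C; then 3, DMPU, −78 °C → rt
Reagents that add atoms: none
Why: Acetylide alkylation (SN2): n-BuLi removes the alkyne proton to give 4, and DMPU makes the lithium acetylide nucleophilic enough to displace the primary bromide of 3; silyl ether and acetal are inert to base and the stereocentre is not involved.

Step 3
Reactants: 5 (7S)-7-(tert-butyldimethylsilyloxy)-1,1-dimethoxydodec-5-yne
Product: 6 (7S)-7-(tert-butyldimethylsilyloxy)-1,1-dimethoxydodecane
Conditions: H2 (1 atm), Pd/C (10%), EtOAc, Et3N (trace), rt
Reagents that add atoms: none
Why: Heterogeneous catalytic hydrogenation of the alkyne to the alkane; the trace of amine keeps the medium non-acidic, so the acetal survives and hydrogenolysis of the propargylic C–O bond is suppressed; the descriptor stays S because the chain towards the acetal still outranks pentyl.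

Step 4
Reactants: 6 (7S)-7-(tert-butyldimethylsilyloxy)-1,1-dimethoxydodecane
Product: 7 (7S)-7-(tert-butyldimethylsilyloxy)dodecanal
Conditions: PPTS (cat.), acetone/H2O (9:1), 50 °C
Reagents that add atoms: water, O
Why: Acid-catalysed acetal hydrolysis through the oxocarbenium ion; pyridinium tosylate is too weak an acid to cleave a secondary TBS ether at a useful rate, and the unbranched aldehyde is used at once to avoid aldol self-condensation.

Step 5
Reactants: 7 (7S)-7-(tert-butyldimethylsilyloxy)dodecanal
Product: 9 (4R,10S)-10-(tert-butyldimethylsilyloxy)pentadec-1-en-4-ol, via diisopinocampheylborinate ester 8 (not isolated)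
Conditions: (−)-Ipc2BOMe, CH2=CHCH2MgBr, Et2O, 0 °C → rt; then 7, Et2O, −78 °C; then 3 M NaOH, 30% H2O2, 0 °C → rt
Reagents that add atoms: allylmagnesium bromide, C=CC[Mg]Br
Why: Brown allylboration through a chair-like six-membered (Zimmerman–Traxler) transition state; the isopinocampheyl groups of the borane made from (−)-B-methoxydiisopinocampheylborane (the (+)-α-pinene series) direct the allyl group to the Si face of an unbranched aliphatic aldehyde, the sense in which this reagent converts simple n-alkanals into (R)-alk-1-en-4-ols, so C4 is set R by reagent control without influence from the distant C10 centre; oxidative work-up cleaves 8 to 9 with the C–O bond intact.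

Step 6
Reactants: 9 (4R,10S)-10-(tert-butyldimethylsilyloxy)pentadec-1-en-4-ol; 10 acryloyl chloride
Product: 11 (4R,10S)-10-(tert-butyldimethylsilyloxy)pentadec-1-en-4-yl prop-2-enoate
Conditions: 10, Et3N, DMAP (cat.), CH2Cl2, 0 °C
Reagents that add atoms: none
Why: DMAP-catalysed O-acylation of a secondary alcohol by an acid chloride (esterification); low temperature and a short reaction time limit polymerisation and conjugate addition to the acrylate, and the carbinol C–O bond is not broken.

Step 7
Reactants: 11 (4R,10S)-10-(tert-butyldimethylsilyloxy)pentadec-1-en-4-yl prop-2-enoate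
Product: 12 (6R)-6-[(6S)-6-(tert-butyldimethylsilyloxy)undecyl]-5,6-dihydro-2H-pyran-2-one
Conditions: second-generation Grubbs catalyst (H2IMes)(PCy3)Cl2Ru=CHPh (5 mol%), CH2Cl2 (0.005 M), 40 °C
Reagents that add atoms: none
Why: Ring-closing olefin metathesis: the ruthenium carbene loads on the electron-rich terminal alkene and closes onto the acrylate, loss of ethene driving the reaction; high dilution favours the six-membered, necessarily Z, enoate over dimers, and the N-heterocyclic carbene catalyst is the one suited to acrylates.

Step 8
Reactants: 12 (6R)-6-[(6S)-6-(tert-butyldimethylsilyloxy)undecyl]-5,6-dihydro-2H-pyran-2-one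
Product: 14 (6R)-3-bromo-6-[(6S)-6-(tert-butyldimethylsilyloxy)undecyl]-5,6-dihydro-2H-pyran-2-one, via trans-dibromide 13 (not isolated)
Conditions: Br2, CH2Cl2, 0 °C → rt; then Et3N, 0 °C → rt
Reagents that add atoms: bromine, BrBr
Why: Bromination–dehydrobromination: anti addition of Br2 across C3=C4 gives 13, and Et3N then removes the acidic C3–H (α to the carbonyl) with expulsion of the C4 bromide (E1cB-type), which leaves bromine on C3 and restores the conjugated double bond; C6 and the silyl ether are not involved.

Step 9
Reactants: 15 methyl acetoacetate
Product: 16 methyl 3-(trimethylsilyloxy)but-2-enoate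
Conditions: TMSCl, Et3N, hexane, rt
Reagents that add atoms: chlorotrimethylsilane, C[Si](C)(C)Cl
Why: O-silylation of the enol form of a β-keto ester (silyl enol ether formation); the E/Z ratio is of no consequence because this double bond is shifted in step 10.

Step 10
Reactants: 16 methyl 3-(trimethylsilyloxy)but-2-enoate
Product: 18 1-methoxy-1,3-bis(trimethylsilyloxy)buta-1,3-diene, via lithium dienolate 17 (not isolated)
Conditions: LiN(iPr)2 (LDA, commercial solution), THF, −78 °C; then TMSCl, −78 → 0 °C; non-aqueous work-up, distillation
Reagents that add atoms: chlorotrimethylsilane, C[Si](C)(C)Cl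
Why: γ-Deprotonation of the vinylogous ester gives the extended enolate 17, which the hard silicon electrophile traps on oxygen (silyl ketene acetal formation); non-aqueous work-up is needed because 18 is hydrolysed by moisture.

Step 11
Reactants: 14 (6R)-3-bromo-6-[(6S)-6-(tert-butyldimethylsilyloxy)undecyl]-5,6-dihydro-2H-pyran-2-one; 18 1-methoxy-1,3-bis(trimethylsilyloxy)buta-1,3-diene
Product: 21 (3R)-3-[(6S)-6-(tert-butyldimethylsilyloxy)undecyl]-6,8-dihydroxyisochroman-1-one, via bromo cycloadduct 19 (not isolated), via aryl bis(trimethylsilyl) ether 20 (not isolated)
Conditions: 18 (3 equiv), toluene, 100 °C (sealed tube); then DBU, 60 °C; then 10% aq. citric acid, THF, rt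
Reagents that add atoms: none
Why: Normal-electron-demand Diels–Alder reaction: the HOMO of 18 is largest at its CH2 terminus and the LUMO of 14 at the β-carbon, so the leading bond is C4a–C5 and the ketene-acetal carbon closes onto the bromine-bearing α-carbon (C8–C8a); a stepwise Michael–Claisen sequence would form the same two bonds. The closest known reaction type is the aromatic annulation of 1,1,3-trioxygenated butadienes with α-halo or α-sulfinyl unsaturated carbonyl compounds used as alkyne equivalents. Ring A is closed as a six-membered carbocycle by an intermolecular suprafacial [4+2] addition across the cyclic Z-alkene, giving the cis-fused adduct 19. The centres created at C4a, C8 and C8a are transient and are erased on aromatisation, so no stereocontrol is needed, while C3 is insulated from the reacting bond by the C4 methylene, has no acidic hydrogen and keeps its R configuration. Aromatisation should begin with ionisation of methoxide from the C8 mixed ketal, assisted by the C6 silyl enol ether, and loss of H5; the resulting bromo-diene (C5=C6, C7=C8) then loses HBr to DBU, a step that cannot be an anti-E2 because H4a and Br8a are cis but is driven by the gain of aromaticity, giving 20. The selectivity needed is regiochemical (oxygen at C6 and C8, not C5 and C7); it is secured by the matched polarisation of the two partners and reinforced by bromine, which lowers the LUMO and supplies the oxidation level of an alkyne. Citric acid hydrolyses only the two aryl trimethylsilyl ethers; the secondary TBS ether and the lactone are stable to it.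

Step 12
Reactants: 21 (3R)-3-[(6S)-6-(tert-butyldimethylsilyloxy)undecyl]-6,8-dihydroxyisochroman-1-one
Product: 22 (3R)-6,8-dihydroxy-3-[(6S)-6-hydroxyundecyl]isochroman-1-one
Conditions: HF·pyridine, pyridine, THF, 0 °C → rt
Reagents that add atoms: none
Why: Fluoride-induced Si–O cleavage driven by the strong Si–F bond (silyl ether deprotection); the buffered, slightly acidic medium avoids phenoxide formation and lactone opening, and no C–O bond is broken, so C3 (R) and C6' (S) are retained.

## Compound list

1 | (S)-oct-1-yn-3-ol | CCCCC[C@H](O)C#C | starting material
2 | (3S)-3-(tert-butyldimethylsilyloxy)oct-1-yne | CCCCC[C@H](O[Si](C)(C)C(C)(C)C)C#C | intermediate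
3 | 4-bromo-1,1-dimethoxybutane | COC(CCCBr)OC | starting material
4 | lithium acetylide of 2 (formed in the flask, not isolated) | CCCCC[C@H](O[Si](C)(C)C(C)(C)C)C#C[Li] | intermediate
5 | (7S)-7-(tert-butyldimethylsilyloxy)-1,1-dimethoxydodec-5-yne | CCCCC[C@H](O[Si](C)(C)C(C)(C)C)C#CCCCC(OC)OC | intermediate
6 | (7S)-7-(tert-butyldimethylsilyloxy)-1,1-dimethoxydodecane | CCCCC[C@H](O[Si](C)(C)C(C)(C)C)CCCCCC(OC)OC | intermediate
7 | (7S)-7-(tert-butyldimethylsilyloxy)dodecanal | CCCCC[C@H](O[Si](C)(C)C(C)(C)C)CCCCCC=O | intermediate
8 | (4R,10S)-10-(tert-butyldimethylsilyloxy)pentadec-1-en-4-yl diisopinocampheylborinate (formed in the flask, not isolated) | CCCCC[C@H](O[Si](C)(C)C(C)(C)C)CCCCC[C@@H](OB([C@@H]1C[C@@H]2C[C@H]([C@H]1C)C2(C)C)[C@@H]1C[C@@H]2C[C@H]([C@H]1C)C2(C)C)CC=C | intermediate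
9 | (4R,10S)-10-(tert-butyldimethylsilyloxy)pentadec-1-en-4-ol | CCCCC[C@H](O[Si](C)(C)C(C)(C)C)CCCCC[C@@H](O)CC=C | intermediate
10 | acryloyl chloride | C=CC(=O)Cl | starting material
11 | (4R,10S)-10-(tert-butyldimethylsilyloxy)pentadec-1-en-4-yl prop-2-enoate | CCCCC[C@H](O[Si](C)(C)C(C)(C)C)CCCCC[C@@H](OC(=O)C=C)CC=C | intermediate
12 | (6R)-6-[(6S)-6-(tert-butyldimethylsilyloxy)undecyl]-5,6-dihydro-2H-pyran-2-one | CCCCC[C@H](O[Si](C)(C)C(C)(C)C)CCCCC[C@@H]1CC=CC(=O)O1 | intermediate
13 | (6R)-3,4-dibromo-6-[(6S)-6-(tert-butyldimethylsilyloxy)undecyl]tetrahydro-2H-pyran-2-one, 3,4-trans, both trans diastereomers (formed in the flask, not isolated) | CCCCC[C@H](O[Si](C)(C)C(C)(C)C)CCCCC[C@@H]1CC(Br)C(Br)C(=O)O1 | intermediate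
14 | (6R)-3-bromo-6-[(6S)-6-(tert-butyldimethylsilyloxy)undecyl]-5,6-dihydro-2H-pyran-2-one | CCCCC[C@H](O[Si](C)(C)C(C)(C)C)CCCCC[C@@H]1CC=C(Br)C(=O)O1 | intermediate
15 | methyl acetoacetate | CC(=O)CC(=O)OC | starting material
16 | methyl 3-(trimethylsilyloxy)but-2-enoate (E/Z mixture) | COC(=O)C=C(C)O[Si](C)(C)C | intermediate
17 | lithium 1-methoxy-3-(trimethylsilyloxy)buta-1,3-dien-1-olate (formed in the flask, not isolated) | [Li]OC(OC)=CC(=C)O[Si](C)(C)C | intermediate
18 | 1-methoxy-1,3-bis(trimethylsilyloxy)buta-1,3-diene | COC(O[Si](C)(C)C)=CC(O[Si](C)(C)C)=C | intermediate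
19 | (3R)-8a-bromo-3-[(6S)-6-(tert-butyldimethylsilyloxy)undecyl]-8-methoxy-6,8-bis(trimethylsilyloxy)-3,4,4a,5,8,8a-hexahydro-1H-isochromen-1-one, cis-fused, mixture at C4a, C8 and C8a (formed in the flask, not isolated) | CCCCC[C@H](O[Si](C)(C)C(C)(C)C)CCCCC[C@@H]1CC2CC(O[Si](C)(C)C)=CC(OC)(O[Si](C)(C)C)C2(Br)C(=O)O1 | intermediate
20 | (3R)-3-[(6S)-6-(tert-butyldimethylsilyloxy)undecyl]-6,8-bis(trimethylsilyloxy)isochroman-1-one (formed in the flask, not isolated) | CCCCC[C@H](O[Si](C)(C)C(C)(C)C)CCCCC[C@@H]1Cc2cc(O[Si](C)(C)C)cc(O[Si](C)(C)C)c2C(=O)O1 | intermediate
21 | (3R)-3-[(6S)-6-(tert-butyldimethylsilyloxy)undecyl]-6,8-dihydroxyisochroman-1-one | CCCCC[C@H](O[Si](C)(C)C(C)(C)C)CCCCC[C@@H]1Cc2cc(O)cc(O)c2C(=O)O1 | intermediate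
22 | (3R)-6,8-dihydroxy-3-[(6S)-6-hydroxyundecyl]isochroman-1-one | CCCCC[C@H](O)CCCCC[C@@H]1Cc2cc(O)cc(O)c2C(=O)O1 | target

## Step count and least certain steps

Total step count: 12. Longest linear sequence: 10 (steps 1 to 8, 11 and 12); steps 9 and 10 form the two-step side branch to 18.

Step 11 (key step). The cycloaddition may be slow compared with thermal and protolytic decay of the diene, because the dienophile is only a β-substituted α-bromo enoate. The dehydrobromination is stereoelectronically handicapped, since the ring-fusion hydrogen and bromine of a concerted adduct are cis. Liberated HBr may also strip silyl groups before aromatisation is complete. The fallback keeps the cycloaddition but replaces bromide by a sulfinyl group, whose thermal syn-elimination matches the cis geometry. It sets out from 14. Palladium-catalysed C–S coupling with thiophenol (Pd2(dba)3, Xantphos, iPr2NEt, dioxane) should give (6R)-6-[(6S)-6-(tert-butyldimethylsilyloxy)undecyl]-3-(phenylsulfanyl)-5,6-dihydro-2H-pyran-2-one F1. Oxidation with one equivalent of mCPBA at −78 °C should give the sulfoxide (6R)-6-[(6S)-6-(tert-butyldimethylsilyloxy)undecyl]-3-(phenylsulfinyl)-5,6-dihydro-2H-pyran-2-one F2 as a mixture of sulfur epimers. Heating F2 with 18 in toluene would give the cis-fused sulfinyl cycloadduct F3, which should lose benzenesulfenic acid and then methanol to give 20. The citric acid work-up then gives 21, where the route is rejoined.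

Step 5. Facial discrimination in the allyl transfer may be incomplete, particularly if magnesium salts are carried into the addition. Any C4 epimer formed cannot be removed later, because the two centres are too far apart to give separable diastereomers. The fallback sets the centre by resolution of an epoxide and sets out from 7. Dimethylsulfonium methylide (Me3SI, KN(SiMe3)2, THF) should give 2-[(6S)-6-(tert-butyldimethylsilyloxy)undecyl]oxirane F4 as a mixture of the two oxirane epimers. Hydrolytic kinetic resolution with the (R,R)-(salen)Co(OAc) complex of trivalent cobalt and 0.55 equivalents of water should leave (2R)-2-[(6S)-6-(tert-butyldimethylsilyloxy)undecyl]oxirane F5; this is the catalyst enantiomer expected to hydrolyse the (S)-configured oxirane. Opening F5 at the terminal carbon with CH2=CHMgBr and catalytic CuI would give 9.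

Step 4. The acid needed to hydrolyse the acetal may also start to cleave the secondary silyl ether, and the unbranched aldehyde may undergo aldol self-condensation during isolation. The fallback brings the terminus in at the alcohol oxidation level and sets out from 2 through 4. Alkylation with 2-(4-bromobutoxy)tetrahydro-2H-pyran would give 2-{[(7S)-7-(tert-butyldimethylsilyloxy)dodec-5-yn-1-yl]oxy}tetrahydro-2H-pyran F6. Hydrogenation over Pd/C would give 2-{[(7S)-7-(tert-butyldimethylsilyloxy)dodecyl]oxy}tetrahydro-2H-pyran F7. PPTS in ethanol at 55 °C should remove only the tetrahydropyranyl group to give (7S)-7-(tert-butyldimethylsilyloxy)dodecan-1-ol F8. Oxidation with Dess–Martin periodinane buffered with NaHCO3 returns to 7 under neutral conditions.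

Step 6. Acylation of the secondary alcohol may be outrun by polymerisation of the acrylate and by conjugate addition of chloride or amine to it, and the ring closure of step 7 depends on clean 11. The fallback builds the enoate by olefination and avoids both the acrylate and the metathesis. It sets out from 9. Ozonolysis (O3, CH2Cl2, −78 °C; PPh3) would give (3R,9S)-9-(tert-butyldimethylsilyloxy)-3-hydroxytetradecanal F9. Still–Gennari olefination with methyl bis(2,2,2-trifluoroethyl)phosphonoacetate, KN(SiMe3)2 and 18-crown-6 should give methyl (2Z,5R,11S)-11-(tert-butyldimethylsilyloxy)-5-hydroxyhexadec-2-enoate F10. Acid-catalysed lactonisation (PPTS, toluene, 60 °C) would then give 12.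

Further compounds

F1 | step 11 | (6R)-6-[(6S)-6-(tert-butyldimethylsilyloxy)undecyl]-3-(phenylsulfanyl)-5,6-dihydro-2H-pyran-2-one | CCCCC[C@H](O[Si](C)(C)C(C)(C)C)CCCCC[C@@H]1CC=C(Sc2ccccc2)C(=O)O1
F2 | step 11 | (6R)-6-[(6S)-6-(tert-butyldimethylsilyloxy)undecyl]-3-(phenylsulfinyl)-5,6-dihydro-2H-pyran-2-one (sulfur epimers) | CCCCC[C@H](O[Si](C)(C)C(C)(C)C)CCCCC[C@@H]1CC=C(S(=O)c2ccccc2)C(=O)O1
F3 | step 11 | (3R)-3-[(6S)-6-(tert-butyldimethylsilyloxy)undecyl]-8-methoxy-8a-(phenylsulfinyl)-6,8-bis(trimethylsilyloxy)-3,4,4a,5,8,8a-hexahydro-1H-isochromen-1-one (cis-fused, mixture of isomers) | CCCCC[C@H](O[Si](C)(C)C(C)(C)C)CCCCC[C@@H]1CC2CC(O[Si](C)(C)C)=CC(OC)(O[Si](C)(C)C)C2(S(=O)c3ccccc3)C(=O)O1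
F4 | step 5 | 2-[(6S)-6-(tert-butyldimethylsilyloxy)undecyl]oxirane (both oxirane epimers) | CCCCC[C@H](O[Si](C)(C)C(C)(C)C)CCCCCC1CO1
F5 | step 5 | (2R)-2-[(6S)-6-(tert-butyldimethylsilyloxy)undecyl]oxirane | CCCCC[C@H](O[Si](C)(C)C(C)(C)C)CCCCC[C@@H]1CO1
F6 | step 4 | 2-{[(7S)-7-(tert-butyldimethylsilyloxy)dodec-5-yn-1-yl]oxy}tetrahydro-2H-pyran (both acetal epimers) | CCCCC[C@H](O[Si](C)(C)C(C)(C)C)C#CCCCCOC1CCCCO1
F7 | step 4 | 2-{[(7S)-7-(tert-butyldimethylsilyloxy)dodecyl]oxy}tetrahydro-2H-pyran (both acetal epimers) | CCCCC[C@H](O[Si](C)(C)C(C)(C)C)CCCCCCOC1CCCCO1
F8 | step 4 | (7S)-7-(tert-butyldimethylsilyloxy)dodecan-1-ol | CCCCC[C@H](O[Si](C)(C)C(C)(C)C)CCCCCCO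
F9 | step 6 | (3R,9S)-9-(tert-butyldimethylsilyloxy)-3-hydroxytetradecanal | CCCCC[C@H](O[Si](C)(C)C(C)(C)C)CCCCC[C@@H](O)CC=O
F10 | step 6 | methyl (2Z,5R,11S)-11-(tert-butyldimethylsilyloxy)-5-hydroxyhexadec-2-enoate | CCCCC[C@H](O[Si](C)(C)C(C)(C)C)CCCCC[C@@H](O)C/C=C\C(=O)OC
A1 | alternative 1 | 2-[(6S)-6-hydroxyundecyl]-5,7-dimethoxy-2,3-dihydro-1H-inden-1-one (racemising at C2) | CCCCC[C@H](O)CCCCCC1Cc2cc(OC)cc(OC)c2C1=O
A2 | alternative 1 | (3R)-3-[(6S)-6-hydroxyundecyl]-6,8-dimethoxyisochroman-1-one | CCCCC[C@H](O)CCCCC[C@@H]1Cc2cc(OC)cc(OC)c2C(=O)O1
A3 | alternative 2 | 6-[(6R,12S)-6,12-bis(tert-butyldimethylsilyloxy)-2,4-dioxoheptadecyl]-2,2-dimethyl-4H-1,3-dioxin-4-one | CC1(C)OC(=O)C=C(CC(=O)CC(=O)C[C@H](O[Si](C)(C)C(C)(C)C)CCCCC[C@@H](O[Si](C)(C)C(C)(C)C)CCCCC)O1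
A4 | alternative 2 | 5-[(2R,8S)-2,8-bis(tert-butyldimethylsilyloxy)tridecyl]-7-hydroxy-2,2-dimethyl-4H-1,3-benzodioxin-4-one | CC1(C)OC(=O)c2c(C[C@H](O[Si](C)(C)C(C)(C)C)CCCCC[C@@H](O[Si](C)(C)C(C)(C)C)CCCCC)cc(O)cc2O1
A5 | alternative 3 | (2R,8S)-8-(tert-butyldimethylsilyloxy)-1-(3,5-dimethoxyphenyl)tridecan-2-ol | CCCCC[C@H](O[Si](C)(C)C(C)(C)C)CCCCC[C@@H](O)Cc1cc(OC)cc(OC)c1
A6 | alternative 3 | (3R)-3-[(6S)-6-(tert-butyldimethylsilyloxy)undecyl]-6,8-dimethoxyisochroman-1-one | CCCCC[C@H](O[Si](C)(C)C(C)(C)C)CCCCC[C@@H]1Cc2cc(OC)cc(OC)c2C(=O)O1
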